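**Assumptions.** The target has no stereocenter. Stereogenic intermediates (5, 6, 10, 15, 17) are racemic and are written without descriptors, except 15, for which one enantiomer is drawn. 3-Bromofuran, LiAlH(Ot-Bu)3 and TMPMgCl·LiCl solution are taken as commercial.

## The problem

The target is a flavone: a 4-pyranone (ring C) fused through C4a–C8a to a benzene ring (ring A) and carrying a guaiacyl ring B at C2. It has no stereocenter, so the difficulty is regiochemical. Five oxygen substituents in three states must each be placed and told apart: free hydroxyls at C5 and C4', methyl ethers at C3, C8 and C3', and a prenyl ether at C7. Ring A is pentasubstituted, only C6 bears hydrogen, and its three oxygens are all different, which is awkward to reach by stepwise substitution of a symmetrical phenol. The prenyl ether rules out hydrogenolysis, strong protic or Lewis acid, and long heating above about 150 °C ([3,3] shift towards C6). The 4-pyranone is opened by hard nucleophiles, and a 5,8-hydroquinone on the way is oxidized by air in base. Stereogenic atoms appear only in intermediates (a carbinol, a hemiacetal, cyclobutenone C4, C4a of a dienone) and are all erased, so none needs control and none can exert it. The enabling feature is that C5–O and C8–O stand para on ring A, flanked by C6–H and C7–O. This is the pattern of the hydroquinone that a 4-alkenyl-4-hydroxy-3-alkoxycyclobutenone gives on heating, and the alkene required, C4a=C8a, is the C5=C6 bond of a monocyclic 4-pyranone that already holds ring B and the C3 methoxy group.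

## Retrosynthesis

**Target 20 back to hydroquinone 18 (via 19).** Only heteroatom bonds are cut at the end: the acyl–O bond of the C4' pivalate in 19 and the O–CH3 bond at C8.
- A pivalate is preferred on ring B because a benzyl ether would need hydrogenolysis (prenyl alkene), an acetal would need acid (prenyl ether), and a silyl ether para to the chromone carbonyl is labile to carbonate.
- The C8 methyl group is held back because the pericyclic step delivers the C8 oxygen as a free hydroxyl.
- In 18 the C5 hydroxyl is hydrogen-bonded to C4=O, so the forward reaction is a mono-methylation of the unchelated C8 hydroxyl under exclusion of air, then a mild methanolysis.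

**Hydroquinone 18 back to cyclobutenone 15 (key cut).** The C4a–C5 bond of ring A is cut and the ring is unravelled, through dienone 17 and vinylketene 16, to 4-hydroxycyclobutenone 15.
- Against the neighbouring cuts inside ring C, this one does not require a pre-formed pentasubstituted benzene. The four substituted carbons C5–C8 collapse to a four-carbon squarate unit whose oxygens are already differentiated (ketone, H, prenyl ether, carbinol).
- The forward reaction must open the four-membered ring with the hydroxyl rotating outward, close onto pyranone C5, and run below the temperature at which the prenyl group migrates.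

**Cyclobutenone 15 back to pyranone 8 and semisquarate 13.** The C8–C8a bond (cyclobutenone C4 to pyranone C6) is cut as a carbonyl addition of the C6-magnesiated pyranone 14 to prenyl semisquarate 13.
- This is the only polar bond between the two halves, and it makes the route convergent.
- The nucleophile must be formed at C6 of 8 and not at C5. It must attack the carbonyl of 13 that is flanked by the alkoxy-bearing carbon (the cross-conjugated, more electrophilic one), not the vinylogous ester carbonyl.
- A hindered magnesium amide is chosen because C6–H, next to the ring oxygen, is the most acidic C–H of 8 and because the organomagnesium tolerates the aryl pivalate.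

**Semisquarate 13 back to 11, 12 and 9.** The vinylic C–O bond of 13 is cut to isopropyl semisquarate 11 and prenol 12. 11 in turn comes from diisopropyl squarate 9 by hydride addition (hydroxy ketone 10) and acid-induced loss of one alkoxy group.
- The prenyl group is introduced after the acid step so that it never meets strong acid.
- The forward reaction is an alkoxy exchange at a vinylogous ester carbon, driven by removing the lower-boiling alcohol.

**Pyranone 8 back to carbinol 5 (via 7 and 6).** The C3 O–CH3 bond is cut to 3-hydroxypyranone 7. Ring C of 7 is then traced to the furyl carbinol 5 by an oxidative ring expansion (hemiacetal 6) followed by acid-induced aromatization.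
- The classical furfuryl alcohol to 3-hydroxy-4-pyranone sequence spends a second equivalent of free halogen on the ring-expanded enone. Here that bromine is already present in 3, so the electron-rich ring B meets only one equivalent of a mild bromonium source.
- The forward reaction needs a buffered oxidation, so that the doubly benzylic carbinol does not ionize, and hot aqueous acid that the pivalate survives.

**Carbinol 5 back to 2 and 3; 2 back to vanillin 1.** The bond between the carbinol carbon and furan C2 is cut to aldehyde 2 and 3-bromo-2-lithiofuran 4, made from 3-bromofuran 3 by deprotonation between oxygen and bromine.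
- Acylating vanillin 1 first avoids addition to a deactivated phenoxide aldehyde and avoids a later phenol-versus-carbinol acylation problem.
- The forward reaction relies on the aldehyde reacting far faster than the hindered aryl pivalate at −78 °C.

## Roads not taken

**Alternative 1: C3 stitched in with a methoxymethylene ylide.**
- *Cut:* C2=C3 and C3–C4 of ring C. Rings A and B are first joined as an aryl ester in tert-butyldimethylsilyl 4,6-bis(benzyloxy)-3-methoxy-2-[(3-methoxy-4-silyloxybenzoyl)oxy]benzoate A1.
- *Key step:* (methoxymethylene)triphenylphosphorane A2 is acylated by the silyl ester. The resulting acyl ylide olefinates the neighbouring aryl ester carbonyl, giving 5,7-bis(benzyloxy)-3,8-dimethoxy-2-[3-methoxy-4-(tert-butyldimethylsilyloxy)phenyl]chromen-4-one A3.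
- *Merits:* ring C forms under nearly neutral conditions, C3 arrives with its methoxy group, and both acyl partners are stable.
- *Weak points:* A1 needs a pentasubstituted salicylic acid whose C8 methoxy group must be placed regioselectively by classical substitution. Its ester carbonyl is flanked by two ortho substituents, which slows ylide acylation. After A3, hydrogenolysis, 7-O-prenylation and desilylation are still required.
- *Comparison:* the end game of this road (5-OH chelated, 7-OH free) is more routine than the organometallic and pericyclic steps chosen here, and in that respect it is the safer plan. The chosen plan offsets this with a ring A whose substitution is fixed by connectivity, a prenyl ether that is never unmasked from a benzyl ether, and a shorter sequence.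

**Alternative 2: Difluoroanisoyl cycloaracylation.**
- *Cut:* C3–C4 and O1–C8a.
- *Key step:* the lithium enolate of 2-methoxy-1-[3-methoxy-4-(tosyloxy)phenyl]ethanone A4 is C-acylated by 2,4-difluoro-3-methoxybenzoyl chloride A5. The diketone enolate oxygen then displaces the ortho fluorine, giving 7-fluoro-3,8-dimethoxy-2-[3-methoxy-4-(tosyloxy)phenyl]chromen-4-one A6 in one pot.
- *Merits:* this is the shortest entry to a 3-methoxyflavone core, from two simple halves. The C7 fluorine, para to the carbonyl, is a handle for displacement by the alkoxide of 12.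
- *Weak points:* A6 has hydrogen at C5. The C5 hydroxyl would have to come from a carbonyl-directed C–H oxidation next to electron-rich rings and, if done late, a prenyl alkene. The alkoxide needed at C7 can also attack C2 of the chromone. Tosylate removal needs forcing base.
- *Comparison:* ring C construction is better precedented here than the pyranone metalation chosen, and the step count to the flavone core is lower. The missing C5 oxygen is a structural deficit, however, whereas the chosen plan delivers all four ring A positions in one step.

**Alternative 3: Aurone dibromide ring expansion.**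
- *Cut:* O1–C2, with ring C arising from a five-membered ring.
- *Key step:* (Z)-4,6-bis(benzyloxy)-2-(4-benzyloxy-3-methoxybenzylidene)-7-methoxybenzofuran-3(2H)-one A7 is brominated to dibromide A8. Aqueous base opens A8 to a phenoxide 1,2-diketone, which closes to 5,7-bis(benzyloxy)-2-(4-benzyloxy-3-methoxyphenyl)-3-hydroxy-8-methoxychromen-4-one A9.
- *Merits:* the reactions are long known, the reagents cheap, and the C3 hydroxyl appears ready for methylation.
- *Weak points:* A7 again needs a pentasubstituted ring A. Bromine can substitute the free C5 position of A7 and ring B. The base step can return aurone-type products. After A9, three benzyl ethers fall together, so the 7-OH and 4'-OH must be told apart in the prenylation.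
- *Comparison:* every step has a classical counterpart, which the chosen plan cannot claim for its coupling step. It is the longest road, though, and leaves the 7-O/4'-O differentiation unsolved, which the chosen plan settles from the first step.

Key step: step 8

## Route

Step 1
Reactants: 1 vanillin
Product: 2 4-formyl-2-methoxyphenyl pivalate
Conditions: PivCl, Et3N, DMAP (cat.), CH2Cl2, 0 °C to rt
Reagents that add atoms: pivaloyl chloride, CC(C)(C)C(=O)Cl
Why: DMAP-catalysed O-acylation of the phenol (nucleophilic acyl substitution); the pivalate removes the deactivating phenoxide from the aldehyde and should survive hindered amide bases, hot dilute acid and K2CO3 in acetone.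

Step 2
Reactants: 3 3-bromofuran; 2 4-formyl-2-methoxyphenyl pivalate
Product: 5 (3-bromofuran-2-yl)(3-methoxy-4-pivaloyloxyphenyl)methanol (racemic), via 3-bromo-2-lithiofuran 4 (not isolated)
Conditions: 3, LiN(i-Pr)2, THF, −78 °C; then 2, −78 °C; aq. NH4Cl
Reagents that add atoms: none
Why: Deprotonation of 3-bromofuran at C2, the position flanked by oxygen and bromine, then 1,2-addition of the heteroaryllithium to the aldehyde, which at −78 °C should react far faster than the hindered aryl pivalate; the carbinol center is formed racemic and is erased in step 3.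

Step 3
Reactants: 5 (3-bromofuran-2-yl)(3-methoxy-4-pivaloyloxyphenyl)methanol
Product: 7 3-hydroxy-2-(3-methoxy-4-pivaloyloxyphenyl)-4H-pyran-4-one, via bromo hemiacetal pyranone 6 (not isolated)
Conditions: NBS (1.05 equiv), NaHCO3, NaOAc, THF/H2O, 0 °C; extractive work-up; then 1 M H2SO4, 1,4-dioxane, 90 °C
Reagents that add atoms: water, O
Why: Achmatowicz oxidative ring expansion of the furyl carbinol gives the 4-bromo-6-hydroxypyranone 6; in hot aqueous acid the anomeric hydroxyl ionizes, water adds at C4, HBr is lost and the 3,4-dione enolizes, as in the final stage of the classical furfuryl alcohol to 3-hydroxy-4-pyranone synthesis. The bromine carried in from 3 supplies the extra oxidation level, so no second equivalent of halogen meets ring B.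

Step 4
Reactants: 7 3-hydroxy-2-(3-methoxy-4-pivaloyloxyphenyl)-4H-pyran-4-one
Product: 8 3-methoxy-2-(3-methoxy-4-pivaloyloxyphenyl)-4H-pyran-4-one
Conditions: MeI, K2CO3, acetone, 50 °C
Reagents that add atoms: iodomethane, CI
Why: Williamson O-alkylation of the acidic enolic hydroxyl, as for other 3-hydroxy-4-pyranones; the aryl pivalate is inert to carbonate in an aprotic solvent.

Step 5
Reactants: 9 diisopropyl squarate
Product: 11 3-isopropoxycyclobut-3-ene-1,2-dione, via 4-hydroxy-2,3-diisopropoxycyclobutenone 10 (not isolated)
Conditions: LiAlH(Ot-Bu)3, THF, −78 to −20 °C; then conc. HCl, CH2Cl2, rt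
Reagents that add atoms: water, O
Why: Mono-reduction of one squarate carbonyl by the hindered hydride, then acid-induced ionization of the carbinol, hydration at the distal alkoxy carbon and loss of isopropanol (allylic transposition), the established entry to semisquarate esters; the new carbonyl oxygen comes from water.

Step 6
Reactants: 11 3-isopropoxycyclobut-3-ene-1,2-dione; 12 prenol
Product: 13 3-(3-methylbut-2-enyloxy)cyclobut-3-ene-1,2-dione
Conditions: 12 (5 equiv), Et3N (cat.), CH2Cl2, rt; i-PrOH removed under reduced pressure, cycle repeated
Reagents that add atoms: none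
Why: Vinylogous transesterification by addition–elimination at the alkoxy-bearing carbon, which in squarate esters is as electrophilic as an acyl carbon; the equilibrium is pushed by excess 12 and removal of the lower-boiling isopropanol, and the prenyl group meets no acid.

Step 7
Reactants: 8 3-methoxy-2-(3-methoxy-4-pivaloyloxyphenyl)-4H-pyran-4-one; 13 3-(3-methylbut-2-enyloxy)cyclobut-3-ene-1,2-dione
Product: 15 4-hydroxy-4-[5-methoxy-6-(3-methoxy-4-pivaloyloxyphenyl)-4-oxo-4H-pyran-2-yl]-3-(prenyloxy)cyclobut-2-en-1-one (racemic), via C6-magnesiated pyranone 14 (not isolated)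
Conditions: TMPMgCl·LiCl (1.1 equiv), THF, −40 °C; then 13, THF, −78 °C; aq. NH4Cl at −78 °C
Reagents that add atoms: none
Why: Deprotonative magnesiation at pyranone C6, the C–H next to the ring oxygen (the counterpart of C2 metalation of chromones by hindered amide bases), then 1,2-addition to the semisquarate carbonyl flanked by the alkoxy carbon, which is not deactivated by vinylogous ester resonance. The carbinol center is formed racemic and is erased in step 8; a cold quench prevents alkoxide-driven ring opening.

Step 8
Reactants: 15 4-hydroxy-4-[5-methoxy-6-(3-methoxy-4-pivaloyloxyphenyl)-4-oxo-4H-pyran-2-yl]-3-(prenyloxy)cyclobut-2-en-1-one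
Product: 18 5,8-dihydroxy-3-methoxy-2-(3-methoxy-4-pivaloyloxyphenyl)-7-(prenyloxy)chromen-4-one, via (Z)-pyranonyl vinylketene 16 (not isolated), via 4a-H cyclohexadienone 17 (not isolated)
Conditions: toluene (degassed), Ar, 110 °C
Reagents that add atoms: none
Why: Heating should open the cyclobutenone by a thermal conrotatory 4π electrocyclic reaction in which the donor hydroxyl at C4 rotates outward, so the pyranonyl group turns inward and lies cis to the ketene in 16. The dienylketene 16 then closes by a thermal disrotatory 6π electrocyclization between the ketene carbon and pyranone C5, forming the C4a–C5 bond and ring A as a six-membered carbocycle (dienone 17). The closure is polarity-matched, since the electrophilic ketene carbon meets the β-carbon of the pyranone enol ether, the position at which 4-pyranones accept electrophiles. Dienone 17 carries its C4a hydrogen between two carbonyls, so enolization to the aromatic 5,8-hydroquinone is fast and irreversible and restores the pyranone conjugation. The closest known reaction type is the thermal rearrangement of 4-aryl-, 4-heteroaryl- and 4-alkenyl-4-hydroxycyclobutenones to hydroquinones (Moore rearrangement). No stereocenter is created that persists, since C4 of 15 and C4a of 17 both become trigonal. The step needs outward rotation of the hydroxyl (secured by its donor character; inward rotation would lead to a butenolide) and 6π closure in preference to [3,3] shift or [2+2] capture by the prenyl group (secured by working at 110 °C, well below the usual range of allyl ether rearrangements). Regiochemistry is not an issue because C5 is the only pyranone position adjacent to the ketene-bearing carbon, and the squarate carbons fix C5–OH, C6–H, C7–O-prenyl and C8–OH by connectivity.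

Step 9
Reactants: 18 5,8-dihydroxy-3-methoxy-2-(3-methoxy-4-pivaloyloxyphenyl)-7-(prenyloxy)chromen-4-one
Product: 19 5-hydroxy-3,8-dimethoxy-2-(3-methoxy-4-pivaloyloxyphenyl)-7-(prenyloxy)chromen-4-one
Conditions: MeI (1.5 equiv), K2CO3 (1.2 equiv), acetone, Ar, rt
Reagents that add atoms: iodomethane, CI
Why: Williamson etherification of the C8 hydroxyl; the C5 hydroxyl is tied up in the hydrogen bond to C4=O and is the least reactive phenol of a flavone, and exclusion of air prevents oxidation of the hydroquinone to the quinone.

Step 10
Reactants: 19 5-hydroxy-3,8-dimethoxy-2-(3-methoxy-4-pivaloyloxyphenyl)-7-(prenyloxy)chromen-4-one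
Product: 20 5,4'-dihydroxy-3,8,3'-trimethoxy-7-prenyloxyflavone
Conditions: K2CO3, MeOH, rt; dilute acid work-up
Reagents that add atoms: none
Why: Base-mediated methanolysis (transesterification) of the aryl pivalate; the methyl ethers, the prenyl ether and the chromone should be untouched.

## Compound list

1 | vanillin (4-hydroxy-3-methoxybenzaldehyde) | COc1cc(C=O)ccc1O | starting material
2 | 4-formyl-2-methoxyphenyl pivalate | COc1cc(C=O)ccc1OC(=O)C(C)(C)C | intermediate
3 | 3-bromofuran | Brc1ccoc1 | starting material
4 | 3-bromo-2-lithiofuran (not isolated) | [Li]c1occc1Br | intermediate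
5 | (3-bromofuran-2-yl)(3-methoxy-4-pivaloyloxyphenyl)methanol (racemic) | COc1cc(C(O)c2occc2Br)ccc1OC(=O)C(C)(C)C | intermediate
6 | 4-bromo-6-hydroxy-2-(3-methoxy-4-pivaloyloxyphenyl)-2H-pyran-3(6H)-one (racemic, mixture of C6 epimers; not isolated) | COc1cc(C2OC(O)C=C(Br)C2=O)ccc1OC(=O)C(C)(C)C | intermediate
7 | 3-hydroxy-2-(3-methoxy-4-pivaloyloxyphenyl)-4H-pyran-4-one | COc1cc(-c2occc(=O)c2O)ccc1OC(=O)C(C)(C)C | intermediate
8 | 3-methoxy-2-(3-methoxy-4-pivaloyloxyphenyl)-4H-pyran-4-one | COc1cc(-c2occc(=O)c2OC)ccc1OC(=O)C(C)(C)C | intermediate
9 | diisopropyl squarate (3,4-diisopropoxycyclobut-3-ene-1,2-dione) | CC(C)OC1=C(OC(C)C)C(=O)C1=O | starting material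
10 | 4-hydroxy-2,3-diisopropoxycyclobut-2-en-1-one (racemic; not isolated) | CC(C)OC1=C(OC(C)C)C(O)C1=O | intermediate
11 | 3-isopropoxycyclobut-3-ene-1,2-dione (isopropyl semisquarate) | CC(C)OC1=CC(=O)C1=O | intermediate
12 | prenol (3-methylbut-2-en-1-ol) | CC(C)=CCO | starting material
13 | 3-(3-methylbut-2-enyloxy)cyclobut-3-ene-1,2-dione (prenyl semisquarate) | CC(C)=CCOC1=CC(=O)C1=O | intermediate
14 | [5-methoxy-6-(3-methoxy-4-pivaloyloxyphenyl)-4-oxo-4H-pyran-2-yl]magnesium chloride, LiCl complex (C6-magnesiated 8; not isolated) | COc1cc(-c2oc([Mg]Cl)cc(=O)c2OC)ccc1OC(=O)C(C)(C)C | intermediate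
15 | 4-hydroxy-4-[5-methoxy-6-(3-methoxy-4-pivaloyloxyphenyl)-4-oxo-4H-pyran-2-yl]-3-(prenyloxy)cyclobut-2-en-1-one (racemic; one enantiomer drawn) | O=C1C=C(OCC=C(C)C)[C@]1(O)c1cc(=O)c(OC)c(-c2ccc(OC(=O)C(C)(C)C)c(OC)c2)o1 | intermediate
16 | (3Z)-4-hydroxy-4-[5-methoxy-6-(3-methoxy-4-pivaloyloxyphenyl)-4-oxo-4H-pyran-2-yl]-3-(prenyloxy)buta-1,3-dien-1-one (vinylketene; not isolated) | O=C=C/C(OCC=C(C)C)=C(/O)c1cc(=O)c(OC)c(-c2ccc(OC(=O)C(C)(C)C)c(OC)c2)o1 | intermediate
17 | 8-hydroxy-3-methoxy-2-(3-methoxy-4-pivaloyloxyphenyl)-7-(prenyloxy)-4aH-chromene-4,5-dione (racemic; not isolated) | COC1=C(c2ccc(OC(=O)C(C)(C)C)c(OC)c2)OC2=C(O)C(OCC=C(C)C)=CC(=O)C2C1=O | intermediate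
18 | 5,8-dihydroxy-3-methoxy-2-(3-methoxy-4-pivaloyloxyphenyl)-7-(prenyloxy)chromen-4-one | COc1cc(-c2oc3c(O)c(OCC=C(C)C)cc(O)c3c(=O)c2OC)ccc1OC(=O)C(C)(C)C | intermediate
19 | 5-hydroxy-3,8-dimethoxy-2-(3-methoxy-4-pivaloyloxyphenyl)-7-(prenyloxy)chromen-4-one | COc1cc(-c2oc3c(OC)c(OCC=C(C)C)cc(O)c3c(=O)c2OC)ccc1OC(=O)C(C)(C)C | intermediate
20 | 5,4'-dihydroxy-3,8,3'-trimethoxy-7-prenyloxyflavone | COc1cc(-c2oc3c(OC)c(OCC=C(C)C)cc(O)c3c(=O)c2OC)ccc1O | target

## Step count and risk

Total: 10 steps. Longest linear sequence: 8 steps (1, 2, 3, 4, 7, 8, 9, 10). The squarate branch (steps 5 and 6) joins at step 7.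

**Step 8 (key step).**
- *What may go wrong:* ring opening may be too slow at 110 °C. At the higher temperature then required, the prenyl vinyl ether can undergo [3,3] shift or the ketene can be captured by the prenyl alkene. The minor inward-hydroxyl rotamer can also drain the reversible equilibrium by lactonization.
- *Fallback:* keep the prenyl group out of the thermolysis. The route is left at 8 and 11, step 6 is skipped, and the route is rejoined at 19. Pyranone 8, magnesiated as in step 7, is added to 11 to give 4-hydroxy-3-isopropoxy-4-[5-methoxy-6-(3-methoxy-4-pivaloyloxyphenyl)-4-oxo-4H-pyran-2-yl]cyclobut-2-en-1-one F1. Thermolysis, now free to run in refluxing xylene, gives 5,8-dihydroxy-7-isopropoxy-3-methoxy-2-(3-methoxy-4-pivaloyloxyphenyl)chromen-4-one F2. Methylation as in step 9 gives the 8-methyl ether F3. BCl3 (CH2Cl2, −78 to 0 °C) cleaves the isopropyl ether selectively to the 7-hydroxy compound F4. Prenyl bromide with K2CO3 in acetone alkylates the only unchelated phenol and gives 19.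

**Step 7.**
- *What may go wrong:* carbonyl-directed metalation at C5 followed by ring fragmentation; self-addition of the magnesiated pyranone to unreacted 8 during a slow deprotonation; conjugate addition–elimination at the alkoxy carbon of 13.
- *Fallback:* replace deprotonation by halogen–metal exchange. From 8, zincation with TMPZnCl·LiCl (THF, rt) and iodolysis give 6-iodo-3-methoxy-2-(3-methoxy-4-pivaloyloxyphenyl)-4H-pyran-4-one F5, at which stage the regiochemistry can be verified. Iodine–magnesium exchange with i-PrMgCl·LiCl at −78 °C generates 14 in the absence of amide base and free 8. Addition of 13 returns the route to 15.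

**Step 6.**
- *What may go wrong:* incomplete alkoxy exchange, or base-induced degradation of the sensitive semisquarate before the equilibrium is shifted.
- *Fallback:* O-alkylation instead of exchange. From 11, hydrolysis with aqueous HCl gives semisquaric acid (3-hydroxycyclobut-3-ene-1,2-dione) F6. Alkylation with prenyl bromide in the presence of Ag2O (Et2O, dark, rt) returns the route to 13.

**Step 3.**
- *What may go wrong:* the brominated furan is oxidized more slowly than a plain furan. This leaves time for ionization of the doubly benzylic carbinol or for bromination of ring B. Partial loss of the pivalate in hot acid is also possible.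
- *Fallback:* oxidize a plain furan and introduce the bromine afterwards. From 2, addition of 2-furyllithium gives furan-2-yl(3-methoxy-4-pivaloyloxyphenyl)methanol F7. Buffered Achmatowicz oxidation gives 6-hydroxy-2-(3-methoxy-4-pivaloyloxyphenyl)-2H-pyran-3(6H)-one F8. α-Bromination of the enone (Br2, CH2Cl2, −78 °C; then Et3N) returns the route to 6, which is taken through the acid stage of step 3.

**Step 9.**
- *What may go wrong:* autoxidation of the hydroquinone to the 5,8-quinone under basic conditions, or partial methylation at C5.
- *Fallback:* fix the C8 methyl ether before ring A exists. From 15, O-methylation of the tertiary hydroxyl (MeI, Ag2O, CH3CN) gives 4-methoxy-4-[5-methoxy-6-(3-methoxy-4-pivaloyloxyphenyl)-4-oxo-4H-pyran-2-yl]-3-(prenyloxy)cyclobut-2-en-1-one F9. Its thermolysis (toluene, 110 °C) follows the same electrocyclic course, cannot lactonize, and delivers 19 directly.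

## Further compounds

F1 | step 8 | 4-hydroxy-3-isopropoxy-4-[5-methoxy-6-(3-methoxy-4-pivaloyloxyphenyl)-4-oxo-4H-pyran-2-yl]cyclobut-2-en-1-one (racemic) | O=C1C=C(OC(C)C)C1(O)c1cc(=O)c(OC)c(-c2ccc(OC(=O)C(C)(C)C)c(OC)c2)o1
F2 | step 8 | 5,8-dihydroxy-7-isopropoxy-3-methoxy-2-(3-methoxy-4-pivaloyloxyphenyl)chromen-4-one | COc1cc(-c2oc3c(O)c(OC(C)C)cc(O)c3c(=O)c2OC)ccc1OC(=O)C(C)(C)C
F3 | step 8 | 5-hydroxy-7-isopropoxy-3,8-dimethoxy-2-(3-methoxy-4-pivaloyloxyphenyl)chromen-4-one | COc1cc(-c2oc3c(OC)c(OC(C)C)cc(O)c3c(=O)c2OC)ccc1OC(=O)C(C)(C)C
F4 | step 8 | 5,7-dihydroxy-3,8-dimethoxy-2-(3-methoxy-4-pivaloyloxyphenyl)chromen-4-one | COc1cc(-c2oc3c(OC)c(O)cc(O)c3c(=O)c2OC)ccc1OC(=O)C(C)(C)C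
F5 | step 7 | 6-iodo-3-methoxy-2-(3-methoxy-4-pivaloyloxyphenyl)-4H-pyran-4-one | COc1cc(-c2oc(I)cc(=O)c2OC)ccc1OC(=O)C(C)(C)C
F6 | step 6 | semisquaric acid (3-hydroxycyclobut-3-ene-1,2-dione) | OC1=CC(=O)C1=O
F7 | step 3 | furan-2-yl(3-methoxy-4-pivaloyloxyphenyl)methanol (racemic) | COc1cc(C(O)c2ccco2)ccc1OC(=O)C(C)(C)C
F8 | step 3 | 6-hydroxy-2-(3-methoxy-4-pivaloyloxyphenyl)-2H-pyran-3(6H)-one (racemic, mixture of C6 epimers) | COc1cc(C2OC(O)C=CC2=O)ccc1OC(=O)C(C)(C)C
F9 | step 9 | 4-methoxy-4-[5-methoxy-6-(3-methoxy-4-pivaloyloxyphenyl)-4-oxo-4H-pyran-2-yl]-3-(prenyloxy)cyclobut-2-en-1-one (racemic) | O=C1C=C(OCC=C(C)C)C1(OC)c1cc(=O)c(OC)c(-c2ccc(OC(=O)C(C)(C)C)c(OC)c2)o1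
A1 | alternative 1 | tert-butyldimethylsilyl 4,6-bis(benzyloxy)-3-methoxy-2-{[3-methoxy-4-(tert-butyldimethylsilyloxy)benzoyl]oxy}benzoate | COc1cc(C(=O)Oc2c(OC)c(OCc3ccccc3)cc(OCc3ccccc3)c2C(=O)O[Si](C)(C)C(C)(C)C)ccc1O[Si](C)(C)C(C)(C)C
A2 | alternative 1 | (methoxymethylene)triphenylphosphorane | COC=P(c1ccccc1)(c1ccccc1)c1ccccc1
A3 | alternative 1 | 5,7-bis(benzyloxy)-3,8-dimethoxy-2-[3-methoxy-4-(tert-butyldimethylsilyloxy)phenyl]chromen-4-one | COc1cc(-c2oc3c(OC)c(OCc4ccccc4)cc(OCc4ccccc4)c3c(=O)c2OC)ccc1O[Si](C)(C)C(C)(C)C
A4 | alternative 2 | 2-methoxy-1-[3-methoxy-4-(tosyloxy)phenyl]ethanone | COCC(=O)c1ccc(OS(=O)(=O)c2ccc(C)cc2)c(OC)c1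
A5 | alternative 2 | 2,4-difluoro-3-methoxybenzoyl chloride | COc1c(F)ccc(C(=O)Cl)c1F
A6 | alternative 2 | 7-fluoro-3,8-dimethoxy-2-[3-methoxy-4-(tosyloxy)phenyl]chromen-4-one | COc1cc(-c2oc3c(OC)c(F)ccc3c(=O)c2OC)ccc1OS(=O)(=O)c1ccc(C)cc1
A7 | alternative 3 | (Z)-4,6-bis(benzyloxy)-2-(4-benzyloxy-3-methoxybenzylidene)-7-methoxybenzofuran-3(2H)-one | COc1cc(/C=C2\Oc3c(OC)c(OCc4ccccc4)cc(OCc4ccccc4)c3C2=O)ccc1OCc1ccccc1
A8 | alternative 3 | 4,6-bis(benzyloxy)-2-bromo-2-[bromo(4-benzyloxy-3-methoxyphenyl)methyl]-7-methoxybenzofuran-3(2H)-one (racemic; relative configuration not specified) | COc1cc(C(Br)C2(Br)Oc3c(OC)c(OCc4ccccc4)cc(OCc4ccccc4)c3C2=O)ccc1OCc1ccccc1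
A9 | alternative 3 | 5,7-bis(benzyloxy)-2-(4-benzyloxy-3-methoxyphenyl)-3-hydroxy-8-methoxychromen-4-one | COc1cc(-c2oc3c(OC)c(OCc4ccccc4)cc(OCc4ccccc4)c3c(=O)c2O)ccc1OCc1ccccc1
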